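Leftover first: any gas the catalyst does not catch goes to decomposed reagent or stays in solution and slows its own transfer, so I reckon how much is caught.

    substrate + target → side product (k1 = 2.79 M⁻¹ h⁻¹)
    dissolved gas → decomposed reagent (k2 = 0.447 h⁻¹)
    substrate + dissolved gas + catalyst → catalyst + target (k3 = 1.04 × 10⁶ M⁻² h⁻¹)
    gas phase ⇌ dissolved gas, rate k4*(csat - [dissolved gas]) (k4 = 0.330 h⁻¹, csat = 3.5 mM)

substrate 0.020 M; gas phase 3.5 mM (held); catalyst 68 µM; time 25 h

* how much target there is at 25 h, in percent of the substrate charged
* concentration of dissolved gas in solution at 6.0 h, in percent of saturation
* the change that raises the amount of target at 25 h, in percent of the substrate charged most ("none" if none brings more than 2 percentage points) (ochre / teal / violet / none)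
* amount of target at 25 h, in percent of the substrate charged, after violet

- ochre: doubling the amount of catalyst, all else as stated
- teal: doubling the transfer coefficient of step 4, all else as stated
- violet: doubling the saturation concentration of gas phase, all else as stated

- percent here means substrate units held: one side product counts as two
- at the start none of the gas is dissolved
- run time (flask): 25 h

At the charged amounts, dissolved gas has a half-life of 0.49 h by step 3 and 1.6 h by step 2, both short against 25 h, so I hold it quasi-steady. Target then forms at k4·csat·c(substrate)/(c(substrate) + cH). Here cH = (k2 + k4)/(k3·c(catalyst)) = 11.0 mM is the half-capture concentration, a half-saturation constant: the substrate level at which the rate is half of k4·csat. Over the run, k4·csat·t gives a gas budget of 28.9 mM.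

For the ceiling I drop step 1. Spending substrate down to c then costs c(start) − c + cH·ln(c(start)/c). Leaving one part in 4 costs 30.2 mM, above the budget, so target stays under 75.0 %.

For the floor I assume substrate stays above one part in 3 up to 12.5 h and above one part in 7 afterwards. I count step 1 here: at the charged substrate, target's half-life by it is 12 h, about half the run. In the first half I give it the full charge of substrate, which still leaves at least 3.93 mM target. In the second half I give it the charge less that target.

| Bound on y | Assumes | Value |
|---|---|---|
| ceiling | no step 1 | 75.0 % |
| floor | substrate levels above | 22.6 % |

The forecast gives 48 % (45 % to 51 %), inside my bracket, with 17.4 %, violet and 70 %: “Violet beats teal, which also adds gas loss, and ochre, which is supply-limited.”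

The flask holds 48.2 % target at 25 h. Dissolved gas stands at 17.3 % of saturation at 6.0 h. The change violet raises target most, by 22 percentage points to 70.2 %, against 16 points for teal and 13 points for ochre. At 25 h it holds 34.3 % as side product. With 0.050 M of substrate, the same cH and budget cap target ever made at 47.3 % of that charge. That neighbour flask has made 42.0 %, of which 18.6 % still stands as target.

The constants stand for no real mixture.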